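The time allowed is 12 s. Four flasks differ in their charge of Z.

in all of them: X 5.0 mM; E 4.50 mM; time 12 s
- green: Z 0.600 mM
- amber: Z 1.20 mM
- teal: Z 2.50 mM
- red: Z 5.00 mM

    X + E ⇌ X.E (K1 = 88 M⁻¹, k1 = 29.0 M⁻¹ s⁻¹)
    Z + E ⇌ Z.E (K2 = 170 M⁻¹, k2 = 25.4 M⁻¹ s⁻¹)

1. amount of X.E at the end, in percent of the X charged for green, amber, teal, red, in this order
2. how that number moves from the first to the last of them (falls all the way / rises, then falls / falls, then rises / rises all the way / hardly changes)

- "hardly changes" means that all values lie within two and a half points (for a concentration: within two and a half percent of the largest)
- run time (green): 12 s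

Where do you start? With the large thing: X and E, with Z left out of the balance for a moment. The quadratic from the first equilibrium constant gives free E of 3.36 mM, or 74.6% of its charge. X.E then stands at 22.8% of the X charged.

And Z? It is the correction. At that free E, Z binds 36.3% of its own charge.

Who pays for the E held in Z.E? Free E and X.E share the bill. When free E falls by one part, X.E gives back 0.262 of a part. So I define the give-back share: the fraction of the E held in Z.E that comes out of X.E, the rest coming out of free E. It is 20.8%.

But you reckon from balance, and the flask runs for a fixed time. Is that allowed? Counting both directions and leaving out the small term for Z itself, Z relaxes with a half-life of 2.95 s. X relaxes with one of 1.29 s, shorter than that of Z. The time allowed holds 4.07 of the longer half-lives, so I reckon from balance.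

Is a large charge of Z still a small drain? Less simply. I correct the bound share of Z once for the fall in free E. The loss of X.E is then 0.877% of the X charged in green, 1.70% in amber, 3.32% in teal and 5.93% in red.

Your row? I commit to 21.9%, 21.1%, 19.5% and 16.9%. Each step up in Z adds to the loss, so the shape is "falls all the way", with 5.1 percentage points between green and red.

The forecast gives 22%, 21.2%, 19.6% and 17%, with the shape "falls all the way", on the ground that “X and Z simply compete for the same E”, and its red figure lies slightly above mine.

The simulation gives 22.0%, 21.2%, 19.6% and 17.0%, and the shape is "falls all the way".

In green, the binding of X had 51% of its turnover up to 12.0 s behind it at 1.20 s, while the binding of Z reached half of its turnover up to that time at 2.18 s. At 12.0 s, green held E at 71.1% and Z at 66.4% of their charges. Its 0.202 mM of Z.E, put through the give-back share, places X.E at 22.0% of the X charged. Red held 1.35 mM of Z.E at 12.0 s, and the same share places X.E at 17.2%, against a reading of 17.0%.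

All constants are invented.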